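**Plan** (halimane numbering: ring A = C1–C5 and C10, ring B = C5–C10, side chain C11–C16)
1. Retrosynthesis cuts the O–S bond, the C16–lactam C3 bond (B-alkyl Suzuki coupling) and the C13–C14 bond (Evans allylation). In the core it then undoes the C1=C10/H-5 pair (allylic transposition of a C1-oxygenated Δ5(10) enone), reverts ring A to a cyclobutanol (C4–C5 cut, C1–C4 re-joined), and cuts C1–C10, C9–CH3, C8–CH3 and the C9 chain bond.
2. Forward: ring B is made first as a (2R,3R)-2,2,3-trisubstituted cyclohexanone. Ring A then arises by an oxidative two-carbon ring expansion of a 1-(cyclohexenyl)-2,2-dimethylcyclobutanol: the four cyclobutane carbons become C1–C4 and the ring-B alkene carbons C10 and C5 are taken up between them. The chain is then extended and the lactam joined last.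
3. Enabling feature: in ring A the gem-dimethyl carbon C4 is bonded to ring-fusion C5, and the C1=C10 alkene lies next to quaternary C9. A carbinol at C1 bonded to C10 can therefore release C4 as a tertiary radical that re-closes 6-endo on C5, and the resulting 1-oxo-Δ5(10) enone carries the handle for a stereospecific 1,3-transposition.
4. Stereochemistry: C8 by catalytic asymmetric conjugate addition; C9 by trans-selective enolate methylation; C5 by CBS reduction at C1 relayed by suprafacial Pd–H delivery; C13 by Evans alkylation.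

Key step: step 7

Remark: the sulfate is made and drawn as the free hydrogen sulfate; in practice it would be handled as a salt and protonated on acidic ion exchange.
Abbreviations: TBDPS = tert-butyldiphenylsilyl; Hal = (1R,2R,4aS)-1,2,5,5-tetramethyl-1,2,3,4,4a,5,6,7-octahydronaphthalen-1-yl (the decalin core).

**Step 1**
Reactants: 1 but-3-en-1-ol
Product: 2 tert-butyl(but-3-en-1-yloxy)diphenylsilane
Conditions: TBDPSCl, imidazole, CH2Cl2, rt
Reagents that add atoms: tert-butyl(chloro)diphenylsilane, CC(C)(C)[Si](Cl)(c1ccccc1)c1ccccc1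
Why: Standard silylation of a primary alcohol, the TBDPS ether being chosen because it should tolerate the organolithium, Lewis-acid and acetic-acid conditions that follow.

**Step 2**
Reactants: 2 tert-butyl(but-3-en-1-yloxy)diphenylsilane; 3 2-iodocyclohex-2-en-1-one
Product: 5 2-[4-(TBDPS-oxy)butyl]cyclohex-2-en-1-one, via B-alkyl-9-BBN adduct 4 (not isolated)
Conditions: 9-BBN, THF, 0 °C → rt; then 3, PdCl2(dppf) (3 mol%), AsPh3, Cs2CO3, DMF/THF/H2O, rt
Reagents that add atoms: none
Why: Anti-Markovnikov hydroboration of the terminal alkene followed by B-alkyl Suzuki–Miyaura coupling with an α-iodoenone, an established route to 2-alkylcyclohexenones.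

**Step 3**
Reactants: 5 2-[4-(TBDPS-oxy)butyl]cyclohex-2-en-1-one
Product: 7 (R)-2-[4-(TBDPS-oxy)butyl]-3-methylcyclohex-1-en-1-yl acetate, via dimethylaluminium enolate 6 (not isolated)
Conditions: Me3Al (1.5 equiv), copper thiophene-2-carboxylate Cu(O2CC4H3S) (2 mol%), binaphthol-derived bis(1-phenylethyl)amine phosphoramidite (4 mol%, the enantiomer that gives 3R), Et2O, −30 °C; then Ac2O, −30 °C → rt
Reagents that add atoms: trimethylaluminium, C[Al](C)C; acetic anhydride, CC(=O)OC(C)=O
Why: Copper-catalysed asymmetric conjugate addition of Me3Al to a 2-substituted cyclohexenone, in which the chiral phosphoramidite–copper complex selects the enone face and sets the methyl-bearing centre (future C8) as R, while O-acetylation of the aluminium enolate stores the enolate regiochemistry.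

**Step 4**
Reactants: 7 (R)-2-[4-(TBDPS-oxy)butyl]-3-methylcyclohex-1-en-1-yl acetate
Product: 9 (2R,3R)-2-[4-(TBDPS-oxy)butyl]-2,3-dimethylcyclohexan-1-one, via lithium enolate 8 (not isolated)
Conditions: MeLi (2.1 equiv), THF, 0 °C; then MeI, DMPU, −78 → 0 °C
Reagents that add atoms: iodomethane, CI
Why: Regiospecific lithium enolate generation from the enol acetate followed by C-alkylation, in which MeI should attack the tetrasubstituted enolate axially and anti to the pseudoaxial C3 methyl group, so that the new quaternary centre (future C9) carries its methyl trans to the C8 methyl (2R).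

**Step 5**
Reactants: 9 (2R,3R)-2-[4-(TBDPS-oxy)butyl]-2,3-dimethylcyclohexan-1-one
Product: 10 2,4,6-triisopropylbenzenesulfonylhydrazone of 9
Conditions: 2,4,6-triisopropylbenzenesulfonylhydrazide, HCl (cat.), MeOH/THF, rt → 40 °C
Reagents that add atoms: 2,4,6-triisopropylbenzenesulfonylhydrazide, CC(C)c1cc(C(C)C)c(S(=O)(=O)NN)c(C(C)C)c1
Why: Acid-catalysed hydrazone condensation, which is known for α,α-disubstituted cyclohexanones and prepares the Shapiro reaction.

**Step 6**
Reactants: 10 2,4,6-triisopropylbenzenesulfonylhydrazone of 9; 11 2,2-dimethylcyclobutan-1-one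
Product: 13 1-[(5R,6R)-6-[4-(TBDPS-oxy)butyl]-5,6-dimethylcyclohex-1-en-1-yl]-2,2-dimethylcyclobutan-1-ol (both carbinol epimers), via vinyllithium 12 (not isolated)
Conditions: n-BuLi (2.2 equiv), THF, −78 → 0 °C; then 11, −78 °C; H2O quench
Reagents that add atoms: none
Why: Shapiro reaction, in which the dianion can form only on the single α-CH2 and collapses to the vinyllithium at the future C10, followed by 1,2-addition to the cyclobutanone, which release of ring strain should favour over enolisation, the new carbinol centre being formed unselectively and destroyed in step 7.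

**Step 7**
Reactants: 13 1-[(5R,6R)-6-[4-(TBDPS-oxy)butyl]-5,6-dimethylcyclohex-1-en-1-yl]-2,2-dimethylcyclobutan-1-ol
Product: 14 (7R,8R)-8-[4-(TBDPS-oxy)butyl]-4,4,7,8-tetramethyl-3,4,5,6,7,8-hexahydronaphthalen-1(2H)-one
Conditions: Mn(OAc)3·2H2O (2.2 equiv, in portions), Cu(OAc)2·H2O (20 mol%), KOAc, degassed MeCN/AcOH (4:1), 50 °C
Reagents that add atoms: none
Why: Proposed new method: ligand exchange should give a trivalent-manganese alkoxide of the strained tertiary cyclobutanol, whose inner-sphere oxidation triggers β-scission of the C1–C4 bond (the bond to the CMe2 carbon) and gives a ring-opened 1-acylcyclohexene with a tertiary alkyl radical at C4. This nucleophilic radical should add in a 6-endo-trig closure to C5, the β-carbon of the s-trans enone just unveiled, so that the four cyclobutane carbons (C1–C4) and the two alkene carbons (C10, C5) become ring A; the tertiary α-keto radical at C10 is then oxidised by divalent copper with loss of H-5, its only β-hydrogen, to give the tetrasubstituted enone, the monovalent copper being re-oxidised by Mn(OAc)3. The closest known reaction types are the silver/persulfate oxidative ring expansion of 1-arylcyclobutanols to 1-tetralones and Mn(OAc)3/Cu(OAc)2 oxidative radical cyclisations, an alkene taking the place of the arene here. No stereocentre is created, since C5 and C10 end up sp2 and the carbinol centre is destroyed, so both epimers of 13 should converge and C5 is left to be set under reagent control in steps 8–10. The step needs regioselective β-scission, 6-endo rather than 5-exo closure, and oxidation only after ring closure: the gem-dimethyl group secures the first (tertiary radical), the fully substituted C10 and the polarity match at C5 secure the second, and a low stationary concentration of oxidant (catalytic copper, portionwise Mn(OAc)3) is meant to secure the third.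

**Step 8**
Reactants: 14 (7R,8R)-8-[4-(TBDPS-oxy)butyl]-4,4,7,8-tetramethyl-3,4,5,6,7,8-hexahydronaphthalen-1(2H)-one
Product: 15 (1R,7R,8R)-8-[4-(TBDPS-oxy)butyl]-4,4,7,8-tetramethyl-1,2,3,4,5,6,7,8-octahydronaphthalen-1-ol
Conditions: (S)-2-methyl-CBS-oxazaborolidine (20 mol%), BH3·SMe2, THF, −30 °C; MeOH quench
Reagents that add atoms: none
Why: Corey–Bakshi–Shibata reduction, in which the catalyst should differentiate the tetrasubstituted alkenyl side (large) from the CH2 side (small) of the carbonyl and give, under reagent control, the 1R allylic alcohol whose hydroxyl is cis to the C9 methyl group.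

**Step 9**
Reactants: 15 (1R,7R,8R)-8-[4-(TBDPS-oxy)butyl]-4,4,7,8-tetramethyl-1,2,3,4,5,6,7,8-octahydronaphthalen-1-ol
Product: 16 formate ester of 15
Conditions: HCO2H, DCC, DMAP (cat.), CH2Cl2, 0 °C → rt
Reagents that add atoms: formic acid, O=CO
Why: Steglich esterification of the secondary allylic alcohol with retention at C1, giving the substrate for the palladium-mediated transposition.

**Step 10**
Reactants: 16 formate ester of 15
Product: 17 tert-butyl(4-Hal-butoxy)diphenylsilane
Conditions: Pd(acac)2 (5 mol%), n-Bu3P (5 mol%), THF, rt → 40 °C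
Reagents that add atoms: none
Why: Palladium-catalysed hydrogenolysis of an allylic formate (Tsuji–Trost type), in which zerovalent palladium ionises the formate with inversion, loss of CO2 gives a palladium hydride, and the hydride is delivered on the metal face to the more substituted allyl terminus C5, so that the alkene moves to C1=C10 and H-5 ends up trans to the original oxygen, that is cis to the C9 side chain (4aS).

**Step 11**
Reactants: 17 tert-butyl(4-Hal-butoxy)diphenylsilane
Product: 18 4-Hal-butan-1-ol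
Conditions: Bu4NF, THF, rt
Reagents that add atoms: none
Why: Fluoride cleavage of the silyl ether, to which the rest of the molecule is inert.

**Step 12**
Reactants: 18 4-Hal-butan-1-ol
Product: 19 4-Hal-butanoic acid
Conditions: TEMPO (20 mol%), PhI(OAc)2 (2.2 equiv), MeCN/H2O (1:1), rt
Reagents that add atoms: water, O
Why: Oxoammonium-mediated oxidation of the primary alcohol through the aldehyde hydrate to the acid, under conditions that should leave the hindered trisubstituted alkene untouched.

**Step 13**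
Reactants: 19 4-Hal-butanoic acid; 20 (R)-4-benzyloxazolidin-2-one
Product: 22 (R)-4-benzyl-3-(4-Hal-butanoyl)oxazolidin-2-one, via mixed pivalic anhydride 21 (not isolated)
Conditions: PivCl, Et3N, THF, −20 °C; then LiCl, 20, −20 °C → rt
Reagents that add atoms: none
Why: N-Acylation of the Evans auxiliary through the mixed pivalic anhydride, which is attacked at its less hindered carbonyl.

**Step 14**
Reactants: 22 (R)-4-benzyl-3-(4-Hal-butanoyl)oxazolidin-2-one
Product: 24 (R)-4-benzyl-3-[(S)-2-(2-Hal-ethyl)pent-4-enoyl]oxazolidin-2-one, via sodium Z-enolate 23 (not isolated)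
Conditions: NaN(SiMe3)2, THF, −78 °C; allyl iodide, −78 → −45 °C
Reagents that add atoms: allyl iodide, C=CCI
Why: Evans asymmetric alkylation, in which the chelated Z-enolate should be attacked by allyl iodide on the face opposite to the benzyl group of the (R)-auxiliary, setting the side-chain centre (future C13; S at this stage, R in the target by change of CIP priorities only).

**Step 15**
Reactants: 24 (R)-4-benzyl-3-[(S)-2-(2-Hal-ethyl)pent-4-enoyl]oxazolidin-2-one
Product: 25 (S)-2-(2-Hal-ethyl)pent-4-en-1-ol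
Conditions: LiBH4, MeOH (1 equiv), Et2O, 0 °C
Reagents that add atoms: none
Why: Reductive cleavage of the imide to the primary alcohol without epimerisation, with recovery of the auxiliary.

**Step 16**
Reactants: 26 3-methylbutan-1-amine; 27 2,5-dimethoxy-2,5-dihydrofuran
Product: 28 1-(3-methylbutyl)-1,5-dihydro-2H-pyrrol-2-one
Conditions: aq. HCl (2 M), rt; then NaHCO3
Reagents that add atoms: none
Why: Acid hydrolysis of the bis-acetal to cis-butenedial, condensation with the primary amine and internal redox isomerisation give the N-alkyl α,β-unsaturated γ-lactam, a known one-flask lactam synthesis.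

**Step 17**
Reactants: 28 1-(3-methylbutyl)-1,5-dihydro-2H-pyrrol-2-one
Product: 30 3-bromo-1-(3-methylbutyl)-1,5-dihydro-2H-pyrrol-2-one, via trans-dibromide 29 (not isolated)
Conditions: Br2, CH2Cl2, 0 °C; then Et3N, 0 °C → rt
Reagents that add atoms: bromine, BrBr
Why: Bromine addition to the conjugated alkene followed by elimination of HBr through loss of the acidic α-proton, the standard bromination–dehydrobromination route to α-bromo enones and α-bromo unsaturated lactams.

**Step 18**
Reactants: 25 (S)-2-(2-Hal-ethyl)pent-4-en-1-ol; 30 3-bromo-1-(3-methylbutyl)-1,5-dihydro-2H-pyrrol-2-one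
Product: 32 3-[(R)-4-(hydroxymethyl)-6-Hal-hexyl]-1-(3-methylbutyl)-1,5-dihydro-2H-pyrrol-2-one, via bis-9-BBN adduct 31 (not isolated)
Conditions: 9-BBN (2.3 equiv), THF, 0 °C → rt; then 30, PdCl2(dppf) (5 mol%), AsPh3, Cs2CO3, DMF/H2O, rt → 40 °C
Reagents that add atoms: none
Why: 9-BBN should hydroborate only the terminal alkene (the trisubstituted ring alkene next to the quaternary carbon is inert, and the free hydroxyl is taken up as a borinate that hydrolyses on work-up), and B-alkyl Suzuki–Miyaura coupling with the α-bromo unsaturated lactam joins C16 to the lactam C3.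

**Step 19**
Reactants: 32 3-[(R)-4-(hydroxymethyl)-6-Hal-hexyl]-1-(3-methylbutyl)-1,5-dihydro-2H-pyrrol-2-one
Product: 33 (R)-2-(2-Hal-ethyl)-5-[1-(3-methylbutyl)-2-oxo-2,5-dihydro-1H-pyrrol-3-yl]pentyl hydrogen sulfate
Conditions: SO3·pyridine, pyridine, rt; aqueous work-up, acidic ion-exchange resin
Reagents that add atoms: sulfur trioxide–pyridine complex, [O-]S(=O)(=O)[n+]1ccccc1
Why: O-Sulfation of the primary alcohol with SO3·pyridine, a mild reagent that should not touch the lactam or the alkenes.

**Compound list**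
1 | but-3-en-1-ol | C=CCCO | starting material
2 | tert-butyl(but-3-en-1-yloxy)diphenylsilane | C=CCCO[Si](c1ccccc1)(c1ccccc1)C(C)(C)C | intermediate
3 | 2-iodocyclohex-2-en-1-one | O=C1CCCC=C1I | starting material
4 | 9-[4-(tert-butyldiphenylsilyloxy)butyl]-9-borabicyclo[3.3.1]nonane (formed in the flask) | CC(C)(C)[Si](OCCCCB1C2CCCC1CCC2)(c1ccccc1)c1ccccc1 | intermediate
5 | 2-[4-(tert-butyldiphenylsilyloxy)butyl]cyclohex-2-en-1-one | O=C1CCCC=C1CCCCO[Si](c1ccccc1)(c1ccccc1)C(C)(C)C | intermediate
6 | dimethylaluminium (R)-2-[4-(tert-butyldiphenylsilyloxy)butyl]-3-methylcyclohex-1-en-1-olate (formed in the flask) | C[Al](C)OC1=C(CCCCO[Si](c2ccccc2)(c2ccccc2)C(C)(C)C)[C@H](C)CCC1 | intermediate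
7 | (R)-2-[4-(tert-butyldiphenylsilyloxy)butyl]-3-methylcyclohex-1-en-1-yl acetate | CC(=O)OC1=C(CCCCO[Si](c2ccccc2)(c2ccccc2)C(C)(C)C)[C@H](C)CCC1 | intermediate
8 | lithium (R)-2-[4-(tert-butyldiphenylsilyloxy)butyl]-3-methylcyclohex-1-en-1-olate (formed in the flask) | [Li]OC1=C(CCCCO[Si](c2ccccc2)(c2ccccc2)C(C)(C)C)[C@H](C)CCC1 | intermediate
9 | (2R,3R)-2-[4-(tert-butyldiphenylsilyloxy)butyl]-2,3-dimethylcyclohexan-1-one | CC(C)(C)[Si](c1ccccc1)(c1ccccc1)OCCCC[C@@]2(C)C(=O)CCC[C@H]2C | intermediate
10 | N'-[(2R,3R)-2-[4-(tert-butyldiphenylsilyloxy)butyl]-2,3-dimethylcyclohexylidene]-2,4,6-triisopropylbenzenesulfonohydrazide | CC(C)(C)[Si](c1ccccc1)(c1ccccc1)OCCCC[C@@]2(C)C(=NNS(=O)(=O)c3c(C(C)C)cc(C(C)C)cc3C(C)C)CCC[C@H]2C | intermediate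
11 | 2,2-dimethylcyclobutan-1-one | CC1(C)CCC1=O | starting material
12 | [(5R,6R)-6-[4-(tert-butyldiphenylsilyloxy)butyl]-5,6-dimethylcyclohex-1-en-1-yl]lithium (formed in the flask) | CC(C)(C)[Si](c1ccccc1)(c1ccccc1)OCCCC[C@@]2(C)C([Li])=CCC[C@H]2C | intermediate
13 | 1-[(5R,6R)-6-[4-(tert-butyldiphenylsilyloxy)butyl]-5,6-dimethylcyclohex-1-en-1-yl]-2,2-dimethylcyclobutan-1-ol (both carbinol epimers) | CC(C)(C)[Si](c1ccccc1)(c1ccccc1)OCCCC[C@@]2(C)C(=CCC[C@H]2C)C3(O)CCC3(C)C | intermediate
14 | (7R,8R)-8-[4-(tert-butyldiphenylsilyloxy)butyl]-4,4,7,8-tetramethyl-3,4,5,6,7,8-hexahydronaphthalen-1(2H)-one | CC(C)(C)[Si](c1ccccc1)(c1ccccc1)OCCCC[C@@]2(C)C3=C(CC[C@H]2C)C(C)(C)CCC3=O | intermediate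
15 | (1R,7R,8R)-8-[4-(tert-butyldiphenylsilyloxy)butyl]-4,4,7,8-tetramethyl-1,2,3,4,5,6,7,8-octahydronaphthalen-1-ol | CC(C)(C)[Si](c1ccccc1)(c1ccccc1)OCCCC[C@@]2(C)C3=C(CC[C@H]2C)C(C)(C)CC[C@H]3O | intermediate
16 | (1R,7R,8R)-8-[4-(tert-butyldiphenylsilyloxy)butyl]-4,4,7,8-tetramethyl-1,2,3,4,5,6,7,8-octahydronaphthalen-1-yl formate | CC(C)(C)[Si](c1ccccc1)(c1ccccc1)OCCCC[C@@]2(C)C3=C(CC[C@H]2C)C(C)(C)CC[C@H]3OC=O | intermediate
17 | tert-butyl{4-[(1R,2R,4aS)-1,2,5,5-tetramethyl-1,2,3,4,4a,5,6,7-octahydronaphthalen-1-yl]butoxy}diphenylsilane | CC(C)(C)[Si](c1ccccc1)(c1ccccc1)OCCCC[C@@]2(C)C3=CCCC(C)(C)[C@@H]3CC[C@H]2C | intermediate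
18 | 4-[(1R,2R,4aS)-1,2,5,5-tetramethyl-1,2,3,4,4a,5,6,7-octahydronaphthalen-1-yl]butan-1-ol | OCCCC[C@@]1(C)C2=CCCC(C)(C)[C@@H]2CC[C@H]1C | intermediate
19 | 4-[(1R,2R,4aS)-1,2,5,5-tetramethyl-1,2,3,4,4a,5,6,7-octahydronaphthalen-1-yl]butanoic acid | OC(=O)CCC[C@@]1(C)C2=CCCC(C)(C)[C@@H]2CC[C@H]1C | intermediate
20 | (R)-4-benzyloxazolidin-2-one | O=C1N[C@H](Cc2ccccc2)CO1 | starting material
21 | 4-Hal-butanoic pivalic anhydride (formed in the flask) | CC(C)(C)C(=O)OC(=O)CCC[C@@]1(C)C2=CCCC(C)(C)[C@@H]2CC[C@H]1C | intermediate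
22 | (R)-4-benzyl-3-{4-[(1R,2R,4aS)-1,2,5,5-tetramethyl-1,2,3,4,4a,5,6,7-octahydronaphthalen-1-yl]butanoyl}oxazolidin-2-one | O=C(CCC[C@@]1(C)C2=CCCC(C)(C)[C@@H]2CC[C@H]1C)N1[C@H](Cc2ccccc2)COC1=O | intermediate
23 | sodium (Z)-enolate of 22 (formed in the flask) | [Na]O/C(=C\CC[C@@]1(C)C2=CCCC(C)(C)[C@@H]2CC[C@H]1C)N1[C@H](Cc2ccccc2)COC1=O | intermediate
24 | (R)-4-benzyl-3-{(S)-2-[2-((1R,2R,4aS)-1,2,5,5-tetramethyl-1,2,3,4,4a,5,6,7-octahydronaphthalen-1-yl)ethyl]pent-4-enoyl}oxazolidin-2-one | C=CC[C@H](CC[C@@]1(C)C2=CCCC(C)(C)[C@@H]2CC[C@H]1C)C(=O)N1[C@H](Cc2ccccc2)COC1=O | intermediate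
25 | (S)-2-[2-((1R,2R,4aS)-1,2,5,5-tetramethyl-1,2,3,4,4a,5,6,7-octahydronaphthalen-1-yl)ethyl]pent-4-en-1-ol | C=CC[C@H](CC[C@@]1(C)C2=CCCC(C)(C)[C@@H]2CC[C@H]1C)CO | intermediate
26 | 3-methylbutan-1-amine | CC(C)CCN | starting material
27 | 2,5-dimethoxy-2,5-dihydrofuran | COC1C=CC(OC)O1 | starting material
28 | 1-(3-methylbutyl)-1,5-dihydro-2H-pyrrol-2-one | CC(C)CCN1CC=CC1=O | intermediate
29 | trans-3,4-dibromo-1-(3-methylbutyl)pyrrolidin-2-one (racemic, formed in the flask) | CC(C)CCN1CC(Br)C(Br)C1=O | intermediate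
30 | 3-bromo-1-(3-methylbutyl)-1,5-dihydro-2H-pyrrol-2-one | CC(C)CCN1CC=C(Br)C1=O | intermediate
31 | bis(9-BBN) adduct of 25, C-borane at C16 and O-borinate (formed in the flask) | C(CC[C@H](CC[C@@]1(C)C2=CCCC(C)(C)[C@@H]2CC[C@H]1C)COB1C2CCCC1CCC2)B1C2CCCC1CCC2 | intermediate
32 | 3-{(R)-4-(hydroxymethyl)-6-[(1R,2R,4aS)-1,2,5,5-tetramethyl-1,2,3,4,4a,5,6,7-octahydronaphthalen-1-yl]hexyl}-1-(3-methylbutyl)-1,5-dihydro-2H-pyrrol-2-one | CC(C)CCN1CC=C(CCC[C@H](CC[C@@]2(C)C3=CCCC(C)(C)[C@@H]3CC[C@H]2C)CO)C1=O | intermediate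
33 | (R)-5-[1-(3-methylbutyl)-2-oxo-2,5-dihydro-1H-pyrrol-3-yl]-2-{2-[(1R,2R,4aS)-1,2,5,5-tetramethyl-1,2,3,4,4a,5,6,7-octahydronaphthalen-1-yl]ethyl}pentyl hydrogen sulfate (CNP0218721.1) | CC(C)CCN1CC=C(CCC[C@H](CC[C@@]2(C)C3=CCCC(C)(C)[C@@H]3CC[C@H]2C)COS(=O)(=O)O)C1=O | target

**Step count**
Total: 19 steps. Longest linear sequence: 17 steps (steps 1–15, 18 and 19); steps 16–17 form the lactam branch.

**Steps most likely to fail and fallbacks**

Step 7 (oxidative ring expansion). What may go wrong: oxidation of the open-chain tertiary radical before it cyclises, hydrogen abstraction by the α-keto radical instead of desaturation, or an acid-induced semipinacol shift of the alkenylcyclobutanol. The fallback builds ring A by a known five-to-six ring expansion and sets out from ketone 9. KN(SiMe3)2 and PhNTf2 give the enol triflate F1, since only one side can enolise. Carbonylative Stille coupling with tributyl(2-methylprop-1-enyl)stannane (Pd(PPh3)4, LiCl, CO, THF) gives the cross-conjugated dienone F2. Nazarov cyclisation (FeCl3 or MeSO3H, CH2Cl2) forms the C4–C5 bond and, because H-5 is the only proton that can be lost, gives the ring-fused 4,4-dimethylcyclopentenone F3. Homologation with trimethylsilyldiazomethane (BF3·OEt2, CH2Cl2, −78 °C), in which the saturated CH2 should migrate in preference to the alkenyl carbon, gives the α-silyl cyclohexenone F4. Protodesilylation (dilute HCl, THF) comes back to the route at enone 14.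

Step 10 (formate hydrogenolysis). What may go wrong: hydride delivery to C1 instead of C5 (plain deoxygenation to the tetrasubstituted olefin) or β-hydride elimination of the hindered allyl complex to dienes. The fallback sets out from alcohol 15. Mitsunobu displacement with 2-nitrobenzenesulfonylhydrazide (PPh3, DEAD, THF, −30 °C) gives, with inversion at C1, the N-allylic sulfonylhydrazine F5. On warming this loses the sulfinic acid to give the allylic diazene F6. Its sigmatropic loss of nitrogen delivers hydrogen to C5 on the face where nitrogen sits, which is the face opposite to the original hydroxyl as in the palladium route, and comes back at 17.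

Step 18 (B-alkyl Suzuki coupling with the bromolactam). What may go wrong: base-induced isomerisation or decomposition of the bromolactam, or slow transmetalation leading to protodeboronation. The fallback builds the lactam ring on the chain and sets out from 25. Amine 26 is N-allylated (allyl bromide, K2CO3) to N-allyl-3-methylbutan-1-amine F7 and acylated with 2-bromoacrylic acid (EDC) to the bromoacrylamide F8. The 9-BBN adduct 31 of 25 is coupled with F8 under the same palladium conditions to the diene amide F9. Ring-closing metathesis with the second-generation Grubbs catalyst RuCl2(H2IMes)(PCy3)(=CHPh) (CH2Cl2, 40 °C) closes the unsaturated lactam and comes back at 32; the hindered ring alkene should not take part.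

**Further compounds**
F1 | step 7 | (5R,6R)-6-[4-(tert-butyldiphenylsilyloxy)butyl]-5,6-dimethylcyclohex-1-en-1-yl trifluoromethanesulfonate | CC(C)(C)[Si](c1ccccc1)(c1ccccc1)OCCCC[C@@]2(C)C(OS(=O)(=O)C(F)(F)F)=CCC[C@H]2C
F2 | step 7 | 1-[(5R,6R)-6-[4-(tert-butyldiphenylsilyloxy)butyl]-5,6-dimethylcyclohex-1-en-1-yl]-3-methylbut-2-en-1-one | CC(C)(C)[Si](c1ccccc1)(c1ccccc1)OCCCC[C@@]2(C)C(C(=O)C=C(C)C)=CCC[C@H]2C
F3 | step 7 | (6R,7R)-7-[4-(tert-butyldiphenylsilyloxy)butyl]-3,3,6,7-tetramethyl-2,3,4,5,6,7-hexahydro-1H-inden-1-one | CC(C)(C)[Si](c1ccccc1)(c1ccccc1)OCCCC[C@@]2(C)C3=C(CC[C@H]2C)C(C)(C)CC3=O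
F4 | step 7 | (7R,8R)-8-[4-(tert-butyldiphenylsilyloxy)butyl]-4,4,7,8-tetramethyl-2-(trimethylsilyl)-3,4,5,6,7,8-hexahydronaphthalen-1(2H)-one | CC(C)(C)[Si](c1ccccc1)(c1ccccc1)OCCCC[C@@]2(C)C3=C(CC[C@H]2C)C(C)(C)CC([Si](C)(C)C)C3=O
F5 | step 10 | N-[(1S,7R,8R)-8-[4-(tert-butyldiphenylsilyloxy)butyl]-4,4,7,8-tetramethyl-1,2,3,4,5,6,7,8-octahydronaphthalen-1-yl]-2-nitrobenzenesulfonohydrazide | CC(C)(C)[Si](c1ccccc1)(c1ccccc1)OCCCC[C@@]2(C)C3=C(CC[C@H]2C)C(C)(C)CC[C@@H]3N(N)S(=O)(=O)c1ccccc1[N+](=O)[O-]
F6 | step 10 | (1S,7R,8R)-8-[4-(tert-butyldiphenylsilyloxy)butyl]-4,4,7,8-tetramethyl-1,2,3,4,5,6,7,8-octahydronaphthalen-1-yldiazene | CC(C)(C)[Si](c1ccccc1)(c1ccccc1)OCCCC[C@@]2(C)C3=C(CC[C@H]2C)C(C)(C)CC[C@@H]3N=N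
F7 | step 18 | N-allyl-3-methylbutan-1-amine | C=CCNCCC(C)C
F8 | step 18 | N-allyl-2-bromo-N-(3-methylbutyl)prop-2-enamide | C=CCN(CCC(C)C)C(=O)C(Br)=C
F9 | step 18 | N-allyl-2-{(R)-4-(hydroxymethyl)-6-[(1R,2R,4aS)-1,2,5,5-tetramethyl-1,2,3,4,4a,5,6,7-octahydronaphthalen-1-yl]hexyl}-N-(3-methylbutyl)prop-2-enamide | C=CCN(CCC(C)C)C(=O)C(=C)CCC[C@H](CC[C@@]1(C)C2=CCCC(C)(C)[C@@H]2CC[C@H]1C)CO
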